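**Retrosynthetic overview**
- Feature: in ring C, C4 is a ketone carbon bound to C4a of ring A and C3 is the carbon that carries ring B. Cutting C3–C4 leaves an A-ring aldehyde (future C4) and a B-ring aryl ketone (future C3) joined through O1 and the C2 methylene.
- Ring C is the only ring built. A carbene-catalysed intramolecular crossed benzoin closes C3–C4 to a 3-aryl-3-hydroxychroman-4-one; dehydration across C2–C3 and removal of four MOM ethers then give the isoflavone.
- O1–C2 comes from SN2 of an A-ring phenoxide (from 2,4,6-trihydroxybenzaldehyde) on a B-ring α-chloroketone, which is made from the B-ring aldehyde by chloromethyllithium addition and oxidation.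
- Ring B is dressed on resorcinol: the C3' prenyl by ortho-lithiation between two OMOM groups, the formyl carbon by a second ortho-lithiation, and the C5' 1,1-dimethylallyl group by Claisen rearrangement of the 4'-O-prenyl ether, whose only free ortho position is C5'.
- Rings A and B are bought as arenes.

Key step: step 12

Remark: the target has no stereocentre; the carbinol centres of 13 and 18 are racemic and both are erased later (oxidation, dehydration). Isoflavone locants are used (O1, C2, C3, C4, C4a–C8a; primed locants for ring B).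

**Step 1**
Reactants: 1 resorcinol
Product: 2 1,3-bis(methoxymethoxy)benzene
Conditions: NaH, MOMCl, DMF, 0 °C → rt
Reagents that add atoms: chloromethyl methyl ether, COCCl
Why: Double Williamson-type O-alkylation of the bis-phenoxide by the reactive α-chloro ether should give the bis-acetal, which serves both as protecting group and as ortho-directing group.

**Step 2**
Reactants: 2 1,3-bis(methoxymethoxy)benzene; 3 prenyl bromide
Product: 5 1,3-bis(methoxymethoxy)-2-(3-methylbut-2-en-1-yl)benzene, via aryllithium 4 (not isolated)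
Conditions: n-BuLi, THF, 0 °C → rt; then CuI (10 mol %), 3, −78 °C → rt
Reagents that add atoms: none
Why: Directed ortho-metalation takes place at C2 between the two cooperating OMOM groups, and copper-catalysed allylation of the aryllithium at the unhindered CH2 end of prenyl bromide should give the linear prenyl arene.

**Step 3**
Reactants: 5 1,3-bis(methoxymethoxy)-2-(3-methylbut-2-en-1-yl)benzene
Product: 8 2,4-bis(methoxymethoxy)-3-(3-methylbut-2-en-1-yl)benzaldehyde, via aryllithium 6 (not isolated), via lithium hemiaminal alkoxide 7 (not isolated)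
Conditions: n-BuLi, TMEDA, THF, −20 → 0 °C; then DMF, 0 °C → rt; H2O
Reagents that add atoms: N,N-dimethylformamide, CN(C)C=O
Why: A second directed ortho-metalation occurs at the ring C–H next to an OMOM group (the two such positions are equivalent), chelation-controlled ring lithiation being expected to outrun deprotonation of the benzylic-allylic CH2, and formylation of the aryllithium with DMF gives the aldehyde once the hemiaminal alkoxide collapses in water.

**Step 4**
Reactants: 8 2,4-bis(methoxymethoxy)-3-(3-methylbut-2-en-1-yl)benzaldehyde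
Product: 9 2,4-dihydroxy-3-(3-methylbut-2-en-1-yl)benzaldehyde
Conditions: 3 M aq HCl, MeOH, 45 °C
Reagents that add atoms: none
Why: Acid-catalysed acetal exchange with methanol should cleave both aryl MOM ethers under conditions mild enough to leave the trisubstituted alkene alone, freeing two phenols that the formyl group can now tell apart.

**Step 5**
Reactants: 9 2,4-dihydroxy-3-(3-methylbut-2-en-1-yl)benzaldehyde; 3 prenyl bromide
Product: 10 2-hydroxy-3-(3-methylbut-2-en-1-yl)-4-[(3-methylbut-2-en-1-yl)oxy]benzaldehyde
Conditions: K2CO3, acetone, 50 °C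
Reagents that add atoms: none
Why: Williamson etherification should be selective for the 4-OH, because the 2-OH is held in a hydrogen bond to the formyl group while the 4-OH, para to the formyl group, is the more acidic and more nucleophilic site.

**Step 6**
Reactants: 10 2-hydroxy-3-(3-methylbut-2-en-1-yl)-4-[(3-methylbut-2-en-1-yl)oxy]benzaldehyde
Product: 11 2,4-dihydroxy-5-(2-methylbut-3-en-2-yl)-3-(3-methylbut-2-en-1-yl)benzaldehyde
Conditions: EtOH–H2O (4:1), 130 °C, sealed tube
Reagents that add atoms: none
Why: The aromatic Claisen rearrangement ([3,3]) of the aryl prenyl ether can only end at C5, the one unsubstituted ortho position (C3 carries the prenyl group), and allyl inversion delivers the 1,1-dimethylallyl group; the protic medium accelerates the shift so that it should run below the temperatures at which abnormal Claisen isomerisation sets in.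

**Step 7**
Reactants: 11 2,4-dihydroxy-5-(2-methylbut-3-en-2-yl)-3-(3-methylbut-2-en-1-yl)benzaldehyde
Product: 12 2,4-bis(methoxymethoxy)-5-(2-methylbut-3-en-2-yl)-3-(3-methylbut-2-en-1-yl)benzaldehyde
Conditions: NaH, MOMCl, DMF, 0 °C → rt
Reagents that add atoms: chloromethyl methyl ether, COCCl
Why: Both hindered phenols are converted into phenoxides by NaH and O-alkylated by the small, reactive MOMCl (Williamson-type acetal formation), giving ethers stable to organolithium, oxidant, carbonate and carbene conditions.

**Step 8**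
Reactants: 12 2,4-bis(methoxymethoxy)-5-(2-methylbut-3-en-2-yl)-3-(3-methylbut-2-en-1-yl)benzaldehyde
Product: 13 racemic 2-chloro-1-[2,4-bis(methoxymethoxy)-5-(2-methylbut-3-en-2-yl)-3-(3-methylbut-2-en-1-yl)phenyl]ethan-1-ol
Conditions: ICH2Cl, MeLi·LiBr, THF, −78 °C; AcOH, −78 °C
Reagents that add atoms: chloroiodomethane, ClCI
Why: Chloromethyllithium, generated by iodine–lithium exchange in the presence of the aldehyde (Barbier conditions), should add to the formyl group faster than it decomposes, and the cold acid quench keeps the chlorohydrin from closing to the epoxide; the new carbinol centre is racemic and is removed in step 9.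

**Step 9**
Reactants: 13 racemic 2-chloro-1-[2,4-bis(methoxymethoxy)-5-(2-methylbut-3-en-2-yl)-3-(3-methylbut-2-en-1-yl)phenyl]ethan-1-ol
Product: 14 2-chloro-1-[2,4-bis(methoxymethoxy)-5-(2-methylbut-3-en-2-yl)-3-(3-methylbut-2-en-1-yl)phenyl]ethan-1-one
Conditions: Dess–Martin periodinane, pyridine, CH2Cl2, 0 °C → rt
Reagents that add atoms: none
Why: Dess–Martin oxidation of the secondary benzylic alcohol should give the α-chloroketone without any electrophilic halogen source, so the two alkenes, the MOM ethers and the C–Cl bond are not touched.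

**Step 10**
Reactants: 15 2,4,6-trihydroxybenzaldehyde
Product: 16 2-hydroxy-4,6-bis(methoxymethoxy)benzaldehyde
Conditions: MOMCl (2.1 equiv), i-Pr2NEt, CH2Cl2, 0 °C → rt
Reagents that add atoms: chloromethyl methyl ether, COCCl
Why: O-Alkylation with MOMCl and a hindered amine base should protect the 4-OH and one ortho OH, while the remaining ortho OH stays free because its hydrogen bond to the formyl group lowers its nucleophilicity (selective Williamson-type protection).

**Step 11**
Reactants: 14 2-chloro-1-[2,4-bis(methoxymethoxy)-5-(2-methylbut-3-en-2-yl)-3-(3-methylbut-2-en-1-yl)phenyl]ethan-1-one; 16 2-hydroxy-4,6-bis(methoxymethoxy)benzaldehyde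
Product: 17 2-{2-[2,4-bis(methoxymethoxy)-5-(2-methylbut-3-en-2-yl)-3-(3-methylbut-2-en-1-yl)phenyl]-2-oxoethoxy}-4,6-bis(methoxymethoxy)benzaldehyde
Conditions: K2CO3, KI (cat.), acetone, rt
Reagents that add atoms: none
Why: Williamson ether synthesis by SN2 displacement at the activated primary carbon of the phenacyl-type chloride (iodide catalysis) forms the O1–C2 ether, and carbonate at room temperature should be too mild to start the Rap–Stoermer aldol condensation to a 2-aroylbenzofuran.

**Step 12**
Reactants: 17 2-{2-[2,4-bis(methoxymethoxy)-5-(2-methylbut-3-en-2-yl)-3-(3-methylbut-2-en-1-yl)phenyl]-2-oxoethoxy}-4,6-bis(methoxymethoxy)benzaldehyde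
Product: 18 racemic 3-[2,4-bis(methoxymethoxy)-5-(2-methylbut-3-en-2-yl)-3-(3-methylbut-2-en-1-yl)phenyl]-3-hydroxy-5,7-bis(methoxymethoxy)chroman-4-one
Conditions: 2-(pentafluorophenyl)-6,7-dihydro-5H-pyrrolo[2,1-c][1,2,4]triazol-2-ium tetrafluoroborate (20 mol %), Et3N (20 mol %), toluene, 40 °C, argon
Reagents that add atoms: none
Why: The triazolylidene freed by Et3N adds to the A-ring formyl group and proton transfer gives the Breslow enaminol, an acyl anion equivalent at the future C4, which attacks the tethered B-ring ketone carbon (future C3); proton transfer and loss of the carbene then leave the tertiary α-hydroxy ketone. The closest known reaction is the carbene-catalysed intramolecular crossed aldehyde–ketone benzoin cyclisation of 2-(2-aryl-2-oxoethoxy)benzaldehydes to 3-aryl-3-hydroxychroman-4-ones. Ring C closes in the 6-exo-trig mode, since the attacked C=O is exocyclic to the ring made of C4, C4a, C8a, O1, C2 and C3. The new C3 carbinol centre is formed under an achiral catalyst and is therefore racemic, which is accepted because step 13 turns C3 into an sp2 carbon. The step needs chemoselectivity for acyl anion addition over base-mediated aldol condensation of the C2 methylene with the aldehyde and over intermolecular benzoin; the weak amine base, the flat electron-poor N-pentafluorophenyl carbene (chosen because the formyl group sits between two alkoxy groups) and the di-ortho substitution of the aldehyde, which disfavours both homodimerisation and aldol attack, are relied on for this. The product ketone is conjugated to the trioxygenated ring A, which should draw the reversible addition towards the cyclised side.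

**Step 13**
Reactants: 18 racemic 3-[2,4-bis(methoxymethoxy)-5-(2-methylbut-3-en-2-yl)-3-(3-methylbut-2-en-1-yl)phenyl]-3-hydroxy-5,7-bis(methoxymethoxy)chroman-4-one
Product: 20 3-[2,4-bis(methoxymethoxy)-5-(2-methylbut-3-en-2-yl)-3-(3-methylbut-2-en-1-yl)phenyl]-5,7-bis(methoxymethoxy)-4H-chromen-4-one, via tertiary sulfamate 19 (not isolated)
Conditions: Burgess reagent, THF, 60 °C
Reagents that add atoms: none
Why: Burgess dehydration: the tertiary benzylic alcohol is sulfamoylated and the sulfamate undergoes thermal syn-elimination with a C2 hydrogen, the only β-hydrogens present, which should give the C2=C3 bond conjugated to C4=O and O1 under neutral conditions that spare the MOM ethers and both alkenes.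

**Step 14**
Reactants: 20 3-[2,4-bis(methoxymethoxy)-5-(2-methylbut-3-en-2-yl)-3-(3-methylbut-2-en-1-yl)phenyl]-5,7-bis(methoxymethoxy)-4H-chromen-4-one
Product: 21 5,7-dihydroxy-3-[2,4-dihydroxy-5-(2-methylbut-3-en-2-yl)-3-(3-methylbut-2-en-1-yl)phenyl]-4H-chromen-4-one
Conditions: 3 M aq HCl, MeOH–THF, 45 °C
Reagents that add atoms: none
Why: Acid-catalysed acetal exchange with methanol should remove all four aryl MOM ethers, the dilute acid and moderate temperature being chosen so that protonation of the prenyl alkene (chroman formation with the flanking 2'- or 4'-OH) stays slower than acetal cleavage.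

**Compound list**
1 | resorcinol | Oc1cccc(O)c1 | starting material
2 | 1,3-bis(methoxymethoxy)benzene | COCOc1cccc(OCOC)c1 | intermediate
3 | prenyl bromide (1-bromo-3-methylbut-2-ene) | CC(C)=CCBr | starting material
4 | 2-lithio-1,3-bis(methoxymethoxy)benzene | [Li]c1c(OCOC)cccc1OCOC | intermediate (not isolated)
5 | 1,3-bis(methoxymethoxy)-2-(3-methylbut-2-en-1-yl)benzene | COCOc1cccc(OCOC)c1CC=C(C)C | intermediate
6 | [2,4-bis(methoxymethoxy)-3-(3-methylbut-2-en-1-yl)phenyl]lithium | [Li]c1ccc(OCOC)c(CC=C(C)C)c1OCOC | intermediate (not isolated)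
7 | lithium (dimethylamino)[2,4-bis(methoxymethoxy)-3-(3-methylbut-2-en-1-yl)phenyl]methanolate | [Li]OC(N(C)C)c1ccc(OCOC)c(CC=C(C)C)c1OCOC | intermediate (not isolated)
8 | 2,4-bis(methoxymethoxy)-3-(3-methylbut-2-en-1-yl)benzaldehyde | O=Cc1ccc(OCOC)c(CC=C(C)C)c1OCOC | intermediate
9 | 2,4-dihydroxy-3-(3-methylbut-2-en-1-yl)benzaldehyde | O=Cc1ccc(O)c(CC=C(C)C)c1O | intermediate
10 | 2-hydroxy-3-(3-methylbut-2-en-1-yl)-4-[(3-methylbut-2-en-1-yl)oxy]benzaldehyde | O=Cc1ccc(OCC=C(C)C)c(CC=C(C)C)c1O | intermediate
11 | 2,4-dihydroxy-5-(2-methylbut-3-en-2-yl)-3-(3-methylbut-2-en-1-yl)benzaldehyde | O=Cc1cc(C(C)(C)C=C)c(O)c(CC=C(C)C)c1O | intermediate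
12 | 2,4-bis(methoxymethoxy)-5-(2-methylbut-3-en-2-yl)-3-(3-methylbut-2-en-1-yl)benzaldehyde | O=Cc1cc(C(C)(C)C=C)c(OCOC)c(CC=C(C)C)c1OCOC | intermediate
13 | racemic 2-chloro-1-[2,4-bis(methoxymethoxy)-5-(2-methylbut-3-en-2-yl)-3-(3-methylbut-2-en-1-yl)phenyl]ethan-1-ol | OC(CCl)c1cc(C(C)(C)C=C)c(OCOC)c(CC=C(C)C)c1OCOC | intermediate
14 | 2-chloro-1-[2,4-bis(methoxymethoxy)-5-(2-methylbut-3-en-2-yl)-3-(3-methylbut-2-en-1-yl)phenyl]ethan-1-one | O=C(CCl)c1cc(C(C)(C)C=C)c(OCOC)c(CC=C(C)C)c1OCOC | intermediate
15 | 2,4,6-trihydroxybenzaldehyde | O=Cc1c(O)cc(O)cc1O | starting material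
16 | 2-hydroxy-4,6-bis(methoxymethoxy)benzaldehyde | O=Cc1c(O)cc(OCOC)cc1OCOC | intermediate
17 | 2-{2-[2,4-bis(methoxymethoxy)-5-(2-methylbut-3-en-2-yl)-3-(3-methylbut-2-en-1-yl)phenyl]-2-oxoethoxy}-4,6-bis(methoxymethoxy)benzaldehyde | O=Cc1c(OCOC)cc(OCOC)cc1OCC(=O)c1cc(C(C)(C)C=C)c(OCOC)c(CC=C(C)C)c1OCOC | intermediate
18 | racemic 3-[2,4-bis(methoxymethoxy)-5-(2-methylbut-3-en-2-yl)-3-(3-methylbut-2-en-1-yl)phenyl]-3-hydroxy-5,7-bis(methoxymethoxy)chroman-4-one | OC1(c2cc(C(C)(C)C=C)c(OCOC)c(CC=C(C)C)c2OCOC)COc2cc(OCOC)cc(OCOC)c2C1=O | intermediate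
19 | triethylammonium salt of the C3 O-[N-(methoxycarbonyl)sulfamate] of 18 | COC(=O)[N-]S(=O)(=O)OC1(c2cc(C(C)(C)C=C)c(OCOC)c(CC=C(C)C)c2OCOC)COc2cc(OCOC)cc(OCOC)c2C1=O.CC[NH+](CC)CC | intermediate (not isolated)
20 | 3-[2,4-bis(methoxymethoxy)-5-(2-methylbut-3-en-2-yl)-3-(3-methylbut-2-en-1-yl)phenyl]-5,7-bis(methoxymethoxy)-4H-chromen-4-one | C=CC(C)(C)c1cc(-c2coc3cc(OCOC)cc(OCOC)c3c2=O)c(OCOC)c(CC=C(C)C)c1OCOC | intermediate
21 | 5,7-dihydroxy-3-[2,4-dihydroxy-5-(2-methylbut-3-en-2-yl)-3-(3-methylbut-2-en-1-yl)phenyl]-4H-chromen-4-one | C=CC(C)(C)c1cc(-c2coc3cc(O)cc(O)c3c2=O)c(O)c(CC=C(C)C)c1O | target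

**Step count**
Total: 14 steps. Longest linear sequence: 13 steps (steps 1–9 and 11–14; step 10 is the one-step A-ring branch).

**Steps most likely to fail, with fallbacks**

Step 12 (key step). The carbene may add only slowly to a formyl group flanked by two alkoxy groups, so that base-mediated aldol condensation of the C2 methylene with the aldehyde, or simple non-conversion, takes over. The fallback gives up the C3–C4 closure and builds ring C by one-carbon insertion on a deoxybenzoin; it sets out from 16 and 12 and comes back at 20, so that steps 8, 9, 11, 12 and 13 are bypassed. Aldehyde 16 is condensed with aniline and diphenyl phosphite (i-PrOH, rt) to the N,P-acetal diphenyl {[2-hydroxy-4,6-bis(methoxymethoxy)phenyl](phenylamino)methyl}phosphonate F1. Horner–Wittig olefination of F1 with aldehyde 12 (Cs2CO3, THF–i-PrOH, rt) should expel diphenyl phosphate and give the N-phenyl enamine of the deoxybenzoin F2, which brief treatment with dilute aqueous acid in THF hydrolyses to 2-[2,4-bis(methoxymethoxy)-5-(2-methylbut-3-en-2-yl)-3-(3-methylbut-2-en-1-yl)phenyl]-1-[2-hydroxy-4,6-bis(methoxymethoxy)phenyl]ethan-1-one F3. Heating F3 with N,N-dimethylformamide dimethyl acetal (toluene, 80 °C) forms the enaminone at the benzylic methylene, and the free phenol closes O1–C2 with loss of dimethylamine to give 20.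

Step 6. The freshly formed phenol may transfer its hydrogen to the new terminal alkene (abnormal Claisen isomerisation of the 1,1-dimethylallyl group), may add to a side chain, or the ether may ionise in the protic medium. The fallback sets out from 10 and comes back at 11. Ether 10 is heated in anhydrous N,N-diethylaniline with N,O-bis(trimethylsilyl)acetamide (170 °C, sealed tube), so that the 2-OH is silylated first and the phenol released by the rearrangement is capped as it forms, giving 5-(2-methylbut-3-en-2-yl)-3-(3-methylbut-2-en-1-yl)-2,4-bis(trimethylsilyloxy)benzaldehyde F4. Both silyl ethers are then cleaved with K2CO3 in MeOH at rt to return 11.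

Step 14. Under protic acid the prenyl alkene may be protonated and trapped by a freed neighbouring phenol before all four acetals are gone. The fallback sets out from 20 and comes back at 21 without a Brønsted acid. Treatment of 20 with TMSOTf and 2,2'-bipyridyl (CH2Cl2, 0 °C → rt) should transfer each methoxymethyl group to the bipyridyl nitrogen and leave the tetrakis(trimethylsilyl) ether of the target, F5, which is hydrolysed by adding water at rt to give 21.

**Further compounds**
F1 | step 12 | diphenyl {[2-hydroxy-4,6-bis(methoxymethoxy)phenyl](phenylamino)methyl}phosphonate | O=P(Oc1ccccc1)(Oc1ccccc1)C(Nc1ccccc1)c1c(O)cc(OCOC)cc1OCOC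
F2 | step 12 | N-phenyl enamine of the deoxybenzoin, 2-{2-[2,4-bis(methoxymethoxy)-5-(2-methylbut-3-en-2-yl)-3-(3-methylbut-2-en-1-yl)phenyl]-1-(phenylamino)ethenyl}-3,5-bis(methoxymethoxy)phenol | Oc1cc(OCOC)cc(OCOC)c1C(Nc1ccccc1)=Cc1cc(C(C)(C)C=C)c(OCOC)c(CC=C(C)C)c1OCOC
F3 | step 12 | 2-[2,4-bis(methoxymethoxy)-5-(2-methylbut-3-en-2-yl)-3-(3-methylbut-2-en-1-yl)phenyl]-1-[2-hydroxy-4,6-bis(methoxymethoxy)phenyl]ethan-1-one | O=C(Cc1cc(C(C)(C)C=C)c(OCOC)c(CC=C(C)C)c1OCOC)c1c(O)cc(OCOC)cc1OCOC
F4 | step 6 | 5-(2-methylbut-3-en-2-yl)-3-(3-methylbut-2-en-1-yl)-2,4-bis(trimethylsilyloxy)benzaldehyde | O=Cc1cc(C(C)(C)C=C)c(O[Si](C)(C)C)c(CC=C(C)C)c1O[Si](C)(C)C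
F5 | step 14 | tetrakis(trimethylsilyl) ether of the target | C=CC(C)(C)c1cc(-c2coc3cc(O[Si](C)(C)C)cc(O[Si](C)(C)C)c3c2=O)c(O[Si](C)(C)C)c(CC=C(C)C)c1O[Si](C)(C)C
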